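**Retrosynthetic overview**
1. Target ⇐ thiolate demethylation and lactone hydrolysis of a 7,19-dimethyl ester 20→12α-lactone; 3β-OH and 12α-OH come from bulky-hydride reductions; C5 (trans A/B) and C6 come from electron-transfer reduction of a 5(6)-enoate and equilibration.
2. Ring A (last): Robinson annulation with Nazarov's reagent (C10–C1, C4–C5) on a ring-B keto lactone, then C4 methylation anti to C20.
3. Ring B: malonate Michael addition (C9–C10) plus Dieckmann condensation (C5–C6) on a bicyclo[3.2.1]octenone; the 12α-O/C20 lactone then locks C10.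
4. Ring D: palladium-mediated cycloalkenylation (C13–C16) of the silyl dienol ether of a 4-allyl-4-(methoxycarbonylmethyl)cyclohexenone (ring C).
5. C8 stereocentre: CBS reduction of 3-allylcyclohexenone and Johnson–Claisen chirality transfer; ring order C → D → B → A.

Assumption: the route is a paper design, not run; labels C1–C20 and α/β are those of the gibberellin skeleton of the target (β = face of H-9, C18, C7 and the C15–C16 bridge; α = face of C19, C20, H-6 and the 12-OH), and methyl 3-oxopent-4-enoate is bought and distilled before use.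

**Route**

Step 1
Reactants: 1 3-ethoxycyclohex-2-en-1-one; 2 allylmagnesium bromide
Product: 4 3-(prop-2-en-1-yl)cyclohex-2-en-1-one, via 1-allyl-3-ethoxycyclohex-2-en-1-ol 3 (not isolated)
Conditions: THF, 0 °C; then 1 M HCl, 0 → 23 °C
Reagents that add atoms: allylmagnesium bromide, C=CC[Mg]Br
Why: 1,2-Grignard addition to the vinylogous ester followed by acid hydrolysis and dehydration (Stork–Danheiser-type transposition) gives the 3-substituted enone, with no stereocentre formed.

Step 2
Reactants: 4 3-(prop-2-en-1-yl)cyclohex-2-en-1-one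
Product: 5 (1R)-3-(prop-2-en-1-yl)cyclohex-2-en-1-ol
Conditions: (S)-1-methyl-3,3-diphenyltetrahydro-1H,3H-pyrrolo[1,2-c][1,3,2]oxazaborole (10 mol %), catecholborane (1.5 equiv), PhMe, −78 °C; aq NaOH work-up
Reagents that add atoms: none
Why: Corey–Bakshi–Shibata reduction, in which the (S)-oxazaborolidine treats the alkenyl arm as the large group and delivers hydride to one carbonyl face to give the (R)-alcohol (about 90% ee expected), while catecholborane at −78 °C leaves the allyl group alone.

Step 3
Reactants: 5 (1R)-3-(prop-2-en-1-yl)cyclohex-2-en-1-ol; 6 trimethyl orthoacetate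
Product: 8 methyl 2-[(1S)-1-(prop-2-en-1-yl)cyclohex-2-en-1-yl]acetate, via mixed ketene acetal 7 (not isolated)
Conditions: MeC(OMe)3 (6 equiv), EtCO2H (5 mol %), xylenes, 140 °C, MeOH distilled off
Reagents that add atoms: trimethyl orthoacetate, CC(OC)(OC)OC
Why: Johnson–Claisen rearrangement through a chair transition state is suprafacial, so the CH2CO2Me group is delivered to the face of C8 that carried the C11 oxygen and the carbinol chirality becomes the quaternary C8 stereocentre.

Step 4
Reactants: 8 methyl 2-[(1S)-1-(prop-2-en-1-yl)cyclohex-2-en-1-yl]acetate; 9 tert-butyl hydroperoxide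
Product: 10 methyl 2-[(1S)-4-oxo-1-(prop-2-en-1-yl)cyclohex-2-en-1-yl]acetate
Conditions: Rh2(C6H10NO)4 (dirhodium tetracaprolactamate, 1 mol %), t-BuOOH (5 equiv), K2CO3, CH2Cl2, 23 °C
Reagents that add atoms: tert-butyl hydroperoxide, CC(C)(C)OO
Why: Radical allylic C–H oxidation attacks the only allylic methylene of the ring alkene (C12; the other allylic position is the quaternary C8) and gives the 4,4-disubstituted enone without touching the stereocentre.

Step 5
Reactants: 10 methyl 2-[(1S)-4-oxo-1-(prop-2-en-1-yl)cyclohex-2-en-1-yl]acetate; 11 tert-butyldimethylsilyl trifluoromethanesulfonate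
Product: 12 methyl 2-[(1R)-4-(tert-butyldimethylsilyloxy)-1-(prop-2-en-1-yl)cyclohexa-2,4-dien-1-yl]acetate
Conditions: TBSOTf (1.3 equiv), Et3N (2 equiv), CH2Cl2, 0 °C
Reagents that add atoms: tert-butyldimethylsilyl trifluoromethanesulfonate, CC(C)(C)[Si](C)(C)OS(=O)(=O)C(F)(F)F
Why: Soft enolisation of the enone can only occur on the C13 side and gives the cross-conjugated silyl dienol ether regiospecifically (the descriptor changes by priority only, not by configuration).

Step 6
Reactants: 12 methyl 2-[(1R)-4-(tert-butyldimethylsilyloxy)-1-(prop-2-en-1-yl)cyclohexa-2,4-dien-1-yl]acetate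
Product: 13 methyl 2-[(1S,5R)-6-methylidene-4-oxobicyclo[3.2.1]oct-2-en-1-yl]acetate
Conditions: Pd(OAc)2 (10 mol %), O2 (1 atm), DMSO, 45 °C
Reagents that add atoms: none
Why: Palladium-promoted oxidative cycloalkenylation of the silyl enol ether (Saegusa-type palladium enolate, 5-exo carbopalladation joining C13 to C16, then β-hydride elimination to the exocyclic methylene); the allyl group reaches C13 only from its own face, so C13 follows from C8.

Step 7
Reactants: 13 methyl 2-[(1S,5R)-6-methylidene-4-oxobicyclo[3.2.1]oct-2-en-1-yl]acetate; 14 dimethyl malonate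
Product: 16 dimethyl 5-methylidene-2,7-dioxooctahydro-1H-3a,6-methanoazulene-1,3-dicarboxylate, via Michael adduct 15 (not isolated)
Conditions: NaOMe (2.5 equiv), MeOH, 65 °C; then PhMe, 110 °C (MeOH distilled off); AcOH
Reagents that add atoms: dimethyl malonate, COC(=O)CC(=O)OC
Why: Michael addition of the malonate to the non-enolisable enone occurs axially on the face anti to the C15–C16 bridge (sets 9β-H), and a thermodynamically driven Dieckmann condensation of the C6 ester enolate onto a malonate ester then closes ring B as the enolisable 2-oxocyclopentane-1,3-dicarboxylate.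

Step 8
Reactants: 16 dimethyl 5-methylidene-2,7-dioxooctahydro-1H-3a,6-methanoazulene-1,3-dicarboxylate
Product: 18 ring B/C/D keto lactone methyl ester (δ-lactone from C20 to the 12α-oxygen), via 12α-hydroxy diester 17 (not isolated)
Conditions: NaH (1.05 equiv), THF, 0 °C; LiBH(s-Bu)3 (1.3 equiv), −78 °C; AcOH; then pyridinium p-toluenesulfonate (0.1 equiv), PhMe, 60 °C
Reagents that add atoms: none
Why: With the 1,3-dicarbonyl masked as its enolate, the bulky borohydride attacks the C12 ketone equatorially from the β face (the α face is blocked by the axial C10 substituent) to give the 12α-alcohol, and acid-catalysed lactonisation onto the syn-axial C10 ester, after C10 equilibrates through its enol, fixes C20 α.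

Step 9
Reactants: 18 ring B/C/D keto lactone methyl ester; 19 methyl 3-oxopent-4-enoate
Product: 21 7,19-dimethyl 3,12α-dihydroxy-18-norgibberella-3,5,16-triene-7,19,20-trioate 20,12-lactone, via Michael adduct 20 (not isolated)
Conditions: Cs2CO3 (0.2 equiv), CH2Cl2, 0 → 23 °C, slow addition of 19; then pyridinium p-toluenesulfonate (0.3 equiv), PhMe, 100 °C, Dean–Stark
Reagents that add atoms: methyl 3-oxopent-4-enoate, C=CC(=O)CC(=O)OC
Why: Robinson annulation with Nazarov's reagent, in which the more acidic keto-lactone carbon C10 adds to the vinyl ketone on the only face the lactone bridge leaves open (C1 enters β, creating quaternary C10) and an acid-catalysed intramolecular Knoevenagel condensation of C4 onto the C5 ketone closes ring A with loss of water.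

Step 10
Reactants: 21 7,19-dimethyl 3,12α-dihydroxy-18-norgibberella-3,5,16-triene-7,19,20-trioate 20,12-lactone; 22 iodomethane
Product: 23 7,19-dimethyl 12α-hydroxy-3-oxogibberella-5,16-diene-7,19,20-trioate 20,12-lactone
Conditions: K2CO3 (3 equiv), MeI (5 equiv), acetone, 40 °C
Reagents that add atoms: iodomethane, CI
Why: Deconjugative α-alkylation of the extended β-keto ester enolate (the classical podocarpic acid tactic), in which methyl iodide attacks C4, the less hindered terminus, from the β face opposite the axial C20 carbonyl so that C19 ends up α and the double bond stays at C5=C6.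

Step 11
Reactants: 23 7,19-dimethyl 12α-hydroxy-3-oxogibberella-5,16-diene-7,19,20-trioate 20,12-lactone
Product: 24 7,19-dimethyl 3β,12α-dihydroxygibberella-5,16-diene-7,19,20-trioate 20,12-lactone
Conditions: LiBH(s-Bu)3 (1.3 equiv), THF, −78 °C; AcOH at −78 °C
Reagents that add atoms: none
Why: Bulky trialkylborohydride reduction of a 4,4-disubstituted cyclohexanone proceeds by equatorial attack and gives the axial 3β-alcohol, and the cold acidic quench avoids retro-aldol cleavage.

Step 12
Reactants: 24 7,19-dimethyl 3β,12α-dihydroxygibberella-5,16-diene-7,19,20-trioate 20,12-lactone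
Product: 26 7,19-dimethyl 3β,12α-dihydroxygibberell-16-ene-7,19,20-trioate 20,12-lactone, via 6-epimer 25 (not isolated)
Conditions: SmI2 (4 equiv), HMPA (10 equiv), MeOH (4 equiv), THF, −78 → 0 °C; aq work-up; then NaOMe (0.3 equiv), MeOH, 0 → 23 °C; AcOH, then pyridinium p-toluenesulfonate (cat.), PhMe, 50 °C
Reagents that add atoms: none
Why: Electron-transfer conjugate reduction of the tetrasubstituted unsaturated ester protonates C5 axially from the β face, away from the axial C19 and C20 groups (trans A/B fusion), and methoxide equilibration then brings C6 to the more stable natural configuration with CO2Me β and trans to C4.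

Step 13
Reactants: 26 7,19-dimethyl 3β,12α-dihydroxygibberell-16-ene-7,19,20-trioate 20,12-lactone; 27 water
Product: 29 3β,12α-dihydroxygibberell-16-ene-7,19,20-trioic acid (the target gibberellin), via diacid lactone 28 (not isolated)
Conditions: LiSPr (8 equiv), HMPA, 23 → 50 °C; then LiOH, THF–H2O, 23 °C; then 1 M HCl to pH 3 at 0 °C, rapid extraction
Reagents that add atoms: water, O
Why: SN2 demethylation of the two hindered methyl esters by thiolate, then saponification of the δ-lactone by acyl–oxygen cleavage (C12 keeps its configuration), frees the three acids and the 12α-OH without epimerisation.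

**Compound list**
1 | 3-ethoxycyclohex-2-en-1-one | CCOC1=CC(=O)CCC1 | starting material
2 | allylmagnesium bromide | C=CC[Mg]Br | starting material
3 | 1-allyl-3-ethoxycyclohex-2-en-1-ol (racemic, formed as its bromomagnesium alkoxide) | C=CCC1(O)C=C(OCC)CCC1 | intermediate
4 | 3-(prop-2-en-1-yl)cyclohex-2-en-1-one | C=CCC1=CC(=O)CCC1 | intermediate
5 | (1R)-3-(prop-2-en-1-yl)cyclohex-2-en-1-ol | C=CCC1=C[C@H](O)CCC1 | intermediate
6 | trimethyl orthoacetate | CC(OC)(OC)OC | starting material
7 | 1-methoxyethenyl ether of 5 (mixed ketene acetal, R at the carbinol carbon) | C=CCC1=C[C@H](OC(=C)OC)CCC1 | intermediate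
8 | methyl 2-[(1S)-1-(prop-2-en-1-yl)cyclohex-2-en-1-yl]acetate | C=CC[C@@]1(CC(=O)OC)C=CCCC1 | intermediate
9 | tert-butyl hydroperoxide | CC(C)(C)OO | starting material
10 | methyl 2-[(1S)-4-oxo-1-(prop-2-en-1-yl)cyclohex-2-en-1-yl]acetate | C=CC[C@@]1(CC(=O)OC)C=CC(=O)CC1 | intermediate
11 | tert-butyldimethylsilyl trifluoromethanesulfonate | CC(C)(C)[Si](C)(C)OS(=O)(=O)C(F)(F)F | starting material
12 | methyl 2-[(1R)-4-(tert-butyldimethylsilyloxy)-1-(prop-2-en-1-yl)cyclohexa-2,4-dien-1-yl]acetate | C=CC[C@@]1(CC(=O)OC)C=CC(O[Si](C)(C)C(C)(C)C)=CC1 | intermediate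
13 | methyl 2-[(1S,5R)-6-methylidene-4-oxobicyclo[3.2.1]oct-2-en-1-yl]acetate (ring C/D enone; C8 and C13 as in the target) | C=C1C[C@]2(CC(=O)OC)C[C@H]1C(=O)C=C2 | intermediate
14 | dimethyl malonate | COC(=O)CC(=O)OC | starting material
15 | dimethyl 2-[(1S,2S,5R)-1-(2-methoxy-2-oxoethyl)-6-methylidene-4-oxobicyclo[3.2.1]octan-2-yl]propanedioate (malonate on C9 α, 9β-H) | C=C1C[C@]2(CC(=O)OC)C[C@H]1C(=O)C[C@H]2C(C(=O)OC)C(=O)OC | intermediate
16 | dimethyl 5-methylidene-2,7-dioxooctahydro-1H-3a,6-methanoazulene-1,3-dicarboxylate (ring B cyclopentanone C5=O with CO2Me on C6 and C10, C12 ketone, 9β-H; C6/C10 epimers and enol forms) | C=C1C[C@]23C[C@H]1C(=O)C[C@H]2C(C(=O)OC)C(=O)C3C(=O)OC | intermediate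
17 | 12α-hydroxy analogue of 16 (C12 ketone reduced, OH α) | C=C1C[C@]23C[C@H]1[C@@H](O)C[C@H]2C(C(=O)OC)C(=O)C3C(=O)OC | intermediate
18 | ring B/C/D keto lactone methyl ester: C5 ketone, CO2Me on C6 (epimers), C10 carboxyl closed as δ-lactone onto the 12α-oxygen (C20 α, 9β-H), 16-methylidene | C=C1C[C@]23C[C@H]1[C@@H]4C[C@H]2[C@@H](C(=O)O4)C(=O)C3C(=O)OC | intermediate
19 | methyl 3-oxopent-4-enoate (Nazarov's reagent, methyl ester) | C=CC(=O)CC(=O)OC | starting material
20 | 18 carrying a 5-methoxy-3,5-dioxopentyl chain on C10 (chain β, C20 α) | C=C1C[C@]23C[C@H]1[C@@H]4C[C@H]2[C@@](CCC(=O)CC(=O)OC)(C(=O)O4)C(=O)C3C(=O)OC | intermediate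
21 | 7,19-dimethyl 3,12α-dihydroxy-18-norgibberella-3,5,16-triene-7,19,20-trioate 20,12-lactone (enol tautomer; 5(6)-ene; 9β-H) | C=C1C[C@]23C[C@H]1[C@@H]4C[C@H]2[C@]5(C(=O)O4)CCC(O)=C(C(=O)OC)C5=C3C(=O)OC | intermediate
22 | iodomethane | CI | starting material
23 | 7,19-dimethyl 12α-hydroxy-3-oxogibberella-5,16-diene-7,19,20-trioate 20,12-lactone (C18 β, C19 α) | C=C1C[C@]23C[C@H]1[C@@H]4C[C@H]2[C@]5(C(=O)O4)CCC(=O)[C@@](C)(C(=O)OC)C5=C3C(=O)OC | intermediate
24 | 7,19-dimethyl 3β,12α-dihydroxygibberella-5,16-diene-7,19,20-trioate 20,12-lactone | C=C1C[C@]23C[C@H]1[C@@H]4C[C@H]2[C@]5(C(=O)O4)CC[C@H](O)[C@@](C)(C(=O)OC)C5=C3C(=O)OC | intermediate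
25 | 6-epimer of 26: 7,19-dimethyl 3β,12α-dihydroxygibberell-16-ene-7,19,20-trioate 20,12-lactone with 5β-H and 6β-H | C=C1C[C@]23C[C@H]1[C@@H]4C[C@H]2[C@]5(C(=O)O4)CC[C@H](O)[C@@](C)(C(=O)OC)[C@H]5[C@H]3C(=O)OC | intermediate
26 | 7,19-dimethyl 3β,12α-dihydroxygibberell-16-ene-7,19,20-trioate 20,12-lactone (5β-H, 6α-H; 7,19-dimethyl ester 20,12-lactone of the target) | C=C1C[C@]23C[C@H]1[C@@H]4C[C@H]2[C@]5(C(=O)O4)CC[C@H](O)[C@@](C)(C(=O)OC)[C@H]5[C@@H]3C(=O)OC | intermediate
27 | water | O | starting material
28 | 3β,12α-dihydroxygibberell-16-ene-7,19,20-trioic acid 20,12-lactone (free 7- and 19-carboxylic acids) | C=C1C[C@]23C[C@H]1[C@@H]4C[C@H]2[C@]5(C(=O)O4)CC[C@H](O)[C@@](C)(C(=O)O)[C@H]5[C@@H]3C(=O)O | intermediate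
29 | 3β,12α-dihydroxygibberell-16-ene-7,19,20-trioic acid (the target gibberellin) | C=C1C[C@]23C[C@H]1[C@@H](O)C[C@H]2[C@]1(C(=O)O)CC[C@H](O)[C@@](C)(C(=O)O)[C@H]1[C@@H]3C(=O)O | target

**Totals and risks**
Total step count: 13. Longest linear sequence: 13 steps (fully linear from 1).

Risk 1 (step 7). The intermolecular malonate addition to the β-carbon next to the quaternary bridgehead may stall or revert. The fallback makes the Michael addition intramolecular and sets out from 13. The ester enolate (LiN(SiMe3)2, THF, −78 °C) is carboxylated with CO2 to the malonic half-ester F1. Chain extension (1,1'-carbonyldiimidazole, then Mg(O2CCH2CO2Me)2, THF) gives the 3-oxopentanedioate F2. Cs2CO3 in MeCN then closes ring B by 5-exo Michael addition of the doubly activated C10 methylene onto C9 from the α face, and the route is rejoined at 16.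

Risk 2 (step 9). The Knoevenagel closure onto the flanked, enolisable C5 ketone may fail, and the following C4 methylation could compete with attack at C6. The fallback forms C4–C5 by cross-coupling, closes ring A by Dieckmann condensation and brings C18 in with the coupling partner; it sets out from 18. Michael addition to methyl acrylate (1,8-diazabicyclo[5.4.0]undec-7-ene cat., CH2Cl2) gives the C10-propanoate keto lactone F3. NaH and PhN(SO2CF3)2 convert the only enolisable side of the C5 ketone into the enol triflate F4. Negishi coupling with BrZnCH(CH3)CO2Me (Pd(PPh3)4, THF, 60 °C) gives the propanoate-substituted enoate F5. LiN(SiMe3)2 (THF, −78 → 0 °C) then acylates the C4 dienolate with the C3 ester; the dienolate keeps its methyl next to the C7 ester, so C19 should end up axial and α. The route is rejoined at 23.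

Risk 3 (step 12). Electron-transfer reduction of the crowded tetrasubstituted enoate may be slow or unselective, and the methoxide equilibration is run with a free 3β-OH, which risks retro-aldol. The fallback uses catalytic hydrogenation after temporary removal of the exocyclic methylene and sets out from 24. OsO4 (cat.) with NaIO4 cleaves only the 16-methylidene to the 17-nor-16-ketone F6. Hydroxyl-directed hydrogenation with [Ir(cod)(PCy3)(py)]PF6 (H2, CH2Cl2) delivers hydrogen to the β face from the 3β-OH, and brief NaOMe/MeOH equilibration of C6 gives the saturated nor-ketone F7. Methylenation with Zn, CH2Br2 and TiCl4 in THF restores the 16-methylidene, and the route is rejoined at 26.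

**Further compounds**
F1 | step 7 | 3-methoxy-2-(6-methylidene-4-oxobicyclo[3.2.1]oct-2-en-1-yl)-3-oxopropanoic acid, bridgeheads as in 13, epimers at the malonate carbon | C=C1C[C@]2(C(C(=O)O)C(=O)OC)C[C@H]1C(=O)C=C2
F2 | step 7 | dimethyl 2-(6-methylidene-4-oxobicyclo[3.2.1]oct-2-en-1-yl)-3-oxopentanedioate, bridgeheads as in 13 | C=C1C[C@]2(C(C(=O)OC)C(=O)CC(=O)OC)C[C@H]1C(=O)C=C2
F3 | step 9 | keto lactone 18 carrying a 3-methoxy-3-oxopropyl group on C10 (chain β, C20 α) | C=C1C[C@]23C[C@H]1[C@@H]4C[C@H]2[C@@](CCC(=O)OC)(C(=O)O4)C(=O)C3C(=O)OC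
F4 | step 9 | C5 enol trifluoromethanesulfonate of F3 (5(6)-ene, CO2Me on C6) | C=C1C[C@]23C[C@H]1[C@@H]4C[C@H]2[C@@](CCC(=O)OC)(C(=O)O4)C(OS(=O)(=O)C(F)(F)F)=C3C(=O)OC
F5 | step 9 | 5(6)-enoate carrying a 1-methoxy-1-oxopropan-2-yl group (C4 with C18 and C19) on C5, C4 epimers | C=C1C[C@]23C[C@H]1[C@@H]4C[C@H]2[C@@](CCC(=O)OC)(C(=O)O4)C(C(C)C(=O)OC)=C3C(=O)OC
F6 | step 12 | 17-nor-16-oxo analogue of 24 | O=C1C[C@]23C[C@H]1[C@@H]4C[C@H]2[C@]5(C(=O)O4)CC[C@H](O)[C@@](C)(C(=O)OC)C5=C3C(=O)OC
F7 | step 12 | 17-nor-16-oxo analogue of 26 (5β-H, 6α-H) | O=C1C[C@]23C[C@H]1[C@@H]4C[C@H]2[C@]5(C(=O)O4)CC[C@H](O)[C@@](C)(C(=O)OC)[C@H]5[C@@H]3C(=O)OC
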